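- I choose to watch the second substrate in this flask, not the starting material.

| flask | starting material | second substrate | enzyme | remark |
|---|---|---|---|---|
| zeta | 0.050 M | 0.050 M | 1.1 µM | the very flask that is asked about, followed so far |
| alpha | 0.10 M | 0.050 M | 1.1 µM | run made earlier |
| flask | 0.050 M | 0.0500 M | 1.1 µM |  |

| run | time / min | product / % | starting material / % |
|---|---|---|---|
| zeta | 6.00 | 10.2 | 90.0 |
| zeta | 12.0 | 20.6 | 81.3 |
| zeta | 20.0 | 34.2 | 69.0 |
| zeta | 25.0 | 39.5 | 62.3 |
| alpha | 15.0 | 12.7 | 86.5 |
| alpha | 30.0 | 23.0 | 76.2 |
| alpha | 40.0 | 28.9 | 69.6 |
| alpha | 60.0 | 36.8 | 62.4 |

(scatter of a reading: 1 percentage point)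

- factor on the rate of making product when 30 % of the starting material are converted if second substrate is charged twice over
- factor on the rate when 30 % of the starting material are converted if enzyme is charged at 0.12 µM instead

- no earlier run changes the charge of enzyme; that part of a forecast is a guess
- no earlier run changes the charge of second substrate; that part of a forecast is a guess

- Two readings seem to clash. Up to its first reading zeta makes 0.850 mM/min of product and alpha 0.847 mM/min, although alpha has twice the starting material. Yet after 60.0 min alpha still holds 62.4 mM, more than zeta's charge, and between 40.0 min and 60.0 min it makes on average 0.395 mM/min.
- Both runs share one charge of second substrate. If it goes one for one with starting material, alpha has 12.4 mM left by then.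
- Equal charges make zeta the symmetric case, where on that assumption both fall alike, and its last reading gives 0.0189 /min. This is my second-substrate clock: the natural logarithm of second substrate charged over second substrate left, divided by time, a pseudo-first-order constant. Alpha's last reading gives 0.0232 /min; both values carry the scatter of the readings.
- I take the rate as following second substrate left, so at 30 % conversion doubling its charge gives 2.43. I guess that the clock scales with enzyme, giving 0.109.
- The forecast says 1.4, “with a wide range”, and 0.105; on the first it differs from me.
- The flask gives 2.00 on doubling, below my 2.43 and above the forecast's 1.4, and 0.109 on the smaller enzyme charge.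

    second substrate + starting complex ⇌ ternary complex (K = 25.0 /M, k = 510 /M/s)
    starting material + enzyme ⇌ starting complex (K = 120 /M, k = 6200 /M/s)
    ternary complex → enzyme + product (k = 100 /s)

- The clock leaves 22.0 % of second substrate in this flask after 80.0 min, where 23.7 % stands. Scaled to the enzyme charge of 0.12 µM it runs at 0.00206 /min, a factor of 0.109 on the rate, and the flask with that charge gives 0.109. In this flask enzyme takes up starting material, forward step alone, at 19000 /min per enzyme as charged, faster than ternary complex releases product at 6000 /min per ternary complex. After 8.00 min in this flask starting complex, the resting state of that moment, holds 69.2 % of the enzyme charged, more than free enzyme at 18.2 % or ternary complex at 12.6 %.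

The data come from a simulation for substances that don't exist.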